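**Retrosynthetic overview**

Gymconopin D (13) is achiral. The strategy rests on the CH2CH2 bridge between C1 of ring A (the 3,5-dimethoxy ring that carries the 4-hydroxybenzyl group at C2) and C1 of the 3-hydroxyphenyl ring B: an ethane with an aryl group at each end is the reduced form of a diarylalkyne.
Disconnection 1: bibenzyl 13 ⇒ diarylalkyne 12 (hydrogenation, which also frees the ring C phenol from its benzyl ether).
Disconnection 2: 12 ⇒ aryl bromide 7 + trimethylsilylacetylene 8 + 3-iodophenol 9, both aryl–C(sp) bonds being made in one pot on the two-carbon linchpin.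
Disconnection 3: 7 ⇒ aldehyde 3 + aryl Grignard reagent 5 (ring A–CH2–ring C bond), and 3 ⇒ bromoarene 1 by formylation.
No ring is built: rings A, B and C are bought as arenes; ring C is joined to ring A first (steps 2 and 3) and ring B last (step 4).

Key step: step 4

Remark on the chemistry: formylation of 1 is assumed to occur mainly at C2 (ortho to bromine, para to one methoxy group) and not at C4 between the two methoxy groups. Carbinol 6 is racemic, and its stereocenter is removed in step 3.

**Route**

Step 1
Reactants: 1 1-bromo-3,5-dimethoxybenzene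
Product: 3 2-bromo-4,6-dimethoxybenzaldehyde, via iminium chloride 2 (not isolated)
Conditions: POCl3, DMF, 0 °C to 90 °C; then H2O, 0 °C to rt
Reagents that add atoms: N,N-dimethylformamide, CN(C)C=O (formyl carbon); water, O (carbonyl oxygen)
Why: Vilsmeier–Haack formylation; the chloroiminium electrophile should attack the position para to one methoxy group and ortho to the other (next to bromine) in preference to the site flanked by two methoxy groups, and hydrolysis of iminium salt 2 releases the aldehyde.

Step 2
Reactants: 3 2-bromo-4,6-dimethoxybenzaldehyde; 4 1-(benzyloxy)-4-bromobenzene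
Product: 6 [4-(benzyloxy)phenyl](2-bromo-4,6-dimethoxyphenyl)methanol (racemic), via Grignard reagent 5 (not isolated)
Conditions: 4, Mg, I2 (cat.), THF, reflux; solution decanted from excess Mg; then 3, THF, 0 °C to rt; sat. aq. NH4Cl
Reagents that add atoms: none
Why: Grignard addition of the preformed arylmagnesium bromide to the aldehyde is faster at 0 °C than halogen–magnesium exchange at the ring A bromide; the carbinol stereocenter is formed without control and is deleted in step 3.

Step 3
Reactants: 6 [4-(benzyloxy)phenyl](2-bromo-4,6-dimethoxyphenyl)methanol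
Product: 7 1-[4-(benzyloxy)benzyl]-2-bromo-4,6-dimethoxybenzene
Conditions: Et3SiH (3 equiv), CF3CO2H (5 equiv), CH2Cl2, 0 °C; then aq. NaHCO3
Reagents that add atoms: none
Why: Ionic hydrogenation; the carbinol ionises readily to a benzhydryl cation stabilised by the ortho and para methoxy groups and the para benzyloxy group, and Et3SiH traps it by hydride transfer at a temperature and acid loading at which the aryl benzyl ether should persist.

Step 4
Reactants: 7 1-[4-(benzyloxy)benzyl]-2-bromo-4,6-dimethoxybenzene; 8 trimethylsilylacetylene; 9 3-iodophenol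
Product: 12 3-({2-[4-(benzyloxy)benzyl]-3,5-dimethoxyphenyl}ethynyl)phenol, via silyl alkyne 10 (not isolated), via terminal alkyne 11 (not isolated)
Conditions: 7, 8 (1.2 equiv), PdCl2(PPh3)2 (5 mol %), CuI (10 mol %), Et3N, DMF (degassed), 80 °C, sealed tube; Ar purge; then 9, CsF, MeOH, H2O, 50 °C
Reagents that add atoms: none
Why: PdCl2(PPh3)2 is reduced in the flask to zerovalent palladium, which inserts into the C–Br bond of 7; transmetalation from the copper acetylide of 8 and reductive elimination give silyl alkyne 10, so the C1(ring A)–C(sp) bond is formed first. Fluoride from CsF then cleaves the C–Si bond and releases terminal alkyne 11 at low stationary concentration, and a second cycle of oxidative addition into the C–I bond of 9, transmetalation and reductive elimination forms the C(sp)–C1(ring B) bond. The closest known reaction type is the one-pot sequential Sonogashira coupling and fluoride-triggered desilylative Sonogashira coupling of trimethylsilylacetylene with two different aryl halides. No ring is closed and no stereocenter is formed. The selectivity needed is the order in which the two arenes are attached: the silyl group keeps the second alkyne terminus inert until CsF is added, the less reactive ortho-benzylated bromide is consumed first under forcing conditions, unreacted 8 is purged before 9 and CsF enter, and the reactive iodide then couples under mild conditions. The free phenol of 9 is tolerated by the amine and fluoride bases, and the aryl benzyl ether, the methyl ethers and the diarylmethane CH2 are inert.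

Step 5
Reactants: 12 3-({2-[4-(benzyloxy)benzyl]-3,5-dimethoxyphenyl}ethynyl)phenol
Product: 13 gymconopin D, 3-{2-[2-(4-hydroxybenzyl)-3,5-dimethoxyphenyl]ethyl}phenol
Conditions: H2 (1 atm), 10% Pd/C, EtOAc/MeOH, rt
Reagents that add atoms: none
Why: Heterogeneous catalytic hydrogenation should saturate the diarylalkyne to the ethane bridge and cleave the aryl benzyl ether by hydrogenolysis in the same operation, while the diarylmethane C–C bonds and the methyl ethers are stable.

**Compound list**

1 | 1-bromo-3,5-dimethoxybenzene | COc1cc(Br)cc(OC)c1 | starting material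
2 | N-[(2-bromo-4,6-dimethoxyphenyl)methylidene]-N-methylmethanaminium chloride | COc1cc(Br)c(C=[N+](C)C)c(OC)c1.[Cl-] | intermediate (not isolated)
3 | 2-bromo-4,6-dimethoxybenzaldehyde | COc1cc(Br)c(C=O)c(OC)c1 | intermediate
4 | 1-(benzyloxy)-4-bromobenzene | Brc1ccc(OCc2ccccc2)cc1 | starting material
5 | 4-(benzyloxy)phenylmagnesium bromide | Br[Mg]c1ccc(OCc2ccccc2)cc1 | intermediate (not isolated)
6 | [4-(benzyloxy)phenyl](2-bromo-4,6-dimethoxyphenyl)methanol (racemic) | COc1cc(Br)c(C(O)c2ccc(OCc3ccccc3)cc2)c(OC)c1 | intermediate
7 | 1-[4-(benzyloxy)benzyl]-2-bromo-4,6-dimethoxybenzene | COc1cc(Br)c(Cc2ccc(OCc3ccccc3)cc2)c(OC)c1 | intermediate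
8 | trimethylsilylacetylene | C#C[Si](C)(C)C | starting material
9 | 3-iodophenol | Oc1cccc(I)c1 | starting material
10 | ({2-[4-(benzyloxy)benzyl]-3,5-dimethoxyphenyl}ethynyl)trimethylsilane | COc1cc(C#C[Si](C)(C)C)c(Cc2ccc(OCc3ccccc3)cc2)c(OC)c1 | intermediate (not isolated)
11 | 2-[4-(benzyloxy)benzyl]-1-ethynyl-3,5-dimethoxybenzene | COc1cc(C#C)c(Cc2ccc(OCc3ccccc3)cc2)c(OC)c1 | intermediate (not isolated)
12 | 3-({2-[4-(benzyloxy)benzyl]-3,5-dimethoxyphenyl}ethynyl)phenol | COc1cc(C#Cc2cccc(O)c2)c(Cc2ccc(OCc3ccccc3)cc2)c(OC)c1 | intermediate
13 | gymconopin D, 3-{2-[2-(4-hydroxybenzyl)-3,5-dimethoxyphenyl]ethyl}phenol | COc1cc(CCc2cccc(O)c2)c(Cc2ccc(O)cc2)c(OC)c1 | target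

**Step count**

Total steps: 5. Longest linear sequence: 5 steps (1 → 3 → 6 → 7 → 12 → 13).

**Steps most likely to fail**

Step 4. Oxidative addition into the ortho-benzylated C–Br bond may be sluggish, the unmasked alkyne may homocouple oxidatively at copper, and silylacetylene 8 carried into the fluoride stage would consume 9 as a symmetrical diarylalkyne. The fallback sets out from 7 and makes the hindered ring A–C(sp) bond by carbonyl homologation instead of palladium chemistry. Bromine–lithium exchange (n-BuLi, THF, −78 °C) and a DMF quench should give 2-[4-(benzyloxy)benzyl]-3,5-dimethoxybenzaldehyde F1. Seyferth–Gilbert homologation with the Ohira–Bestmann reagent (dimethyl (1-diazo-2-oxopropyl)phosphonate, K2CO3, MeOH, rt) should convert F1 into terminal alkyne 11, which is now isolated. A single Sonogashira coupling of 11 with the reactive iodide 9 (PdCl2(PPh3)2, CuI, Et3N, THF, rt) brings the route back at 12.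

Step 1. The electrophile may attack C4 between the two methoxy groups in competition with C2, and the regioisomeric aldehydes may be hard to separate. The fallback fixes the substitution pattern by purchase, sets out from Grignard reagent 5 and comes back at 12. Commercial 2-hydroxy-4,6-dimethoxybenzaldehyde F2 is treated with an excess of 5 (THF, 0 °C; the first equivalent deprotonates the phenol) to give the racemic carbinol 2-{[4-(benzyloxy)phenyl](hydroxy)methyl}-3,5-dimethoxyphenol F3. Ionic hydrogenation (Et3SiH, CF3CO2H, CH2Cl2, 0 °C) should give 2-[4-(benzyloxy)benzyl]-3,5-dimethoxyphenol F4, and Tf2O with pyridine (CH2Cl2, 0 °C) the triflate 2-[4-(benzyloxy)benzyl]-3,5-dimethoxyphenyl trifluoromethanesulfonate F5. F5 takes the place of bromide 7 in the one-pot coupling of step 4 (through 10 and 11).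

Step 3. The acid may remove or shift the benzyl group of the ring C ether, and the doubly stabilised benzhydryl cation may be captured by an electron-rich arene before hydride transfer. The fallback forms the diarylmethane bond without any cation, sets out from 3 and comes back at 7. Reduction with NaBH4 (MeOH, 0 °C) should give (2-bromo-4,6-dimethoxyphenyl)methanol F6. SOCl2 (CH2Cl2, 0 °C) should give 1-bromo-2-(chloromethyl)-3,5-dimethoxybenzene F7, which is used at once. Copper-catalysed coupling of F7 with Grignard reagent 5 (Li2CuCl4 cat., THF, −20 °C) should be selective for the benzylic chloride over the aryl bromide and deliver 7.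

**Further compounds**

F1 | step 4 | 2-[4-(benzyloxy)benzyl]-3,5-dimethoxybenzaldehyde | COc1cc(C=O)c(Cc2ccc(OCc3ccccc3)cc2)c(OC)c1
F2 | step 1 | 2-hydroxy-4,6-dimethoxybenzaldehyde (purchased) | COc1cc(O)c(C=O)c(OC)c1
F3 | step 1 | 2-{[4-(benzyloxy)phenyl](hydroxy)methyl}-3,5-dimethoxyphenol (racemic) | COc1cc(O)c(C(O)c2ccc(OCc3ccccc3)cc2)c(OC)c1
F4 | step 1 | 2-[4-(benzyloxy)benzyl]-3,5-dimethoxyphenol | COc1cc(O)c(Cc2ccc(OCc3ccccc3)cc2)c(OC)c1
F5 | step 1 | 2-[4-(benzyloxy)benzyl]-3,5-dimethoxyphenyl trifluoromethanesulfonate | COc1cc(OS(=O)(=O)C(F)(F)F)c(Cc2ccc(OCc3ccccc3)cc2)c(OC)c1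
F6 | step 3 | (2-bromo-4,6-dimethoxyphenyl)methanol | COc1cc(Br)c(CO)c(OC)c1
F7 | step 3 | 1-bromo-2-(chloromethyl)-3,5-dimethoxybenzene | COc1cc(Br)c(CCl)c(OC)c1
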